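**Retrosynthetic overview**
1. Target 22 ← intramolecular Diels–Alder reaction of open-chain (2E,4Z,6S,7E,9E,11E,13E)-hexaenoic acid 21; the six-membered ring ([4+2]) and the five-membered ring (closed by the tether) form together in the last step, and C6 controls the four new stereocentres.
2. 21 ← methyl ester 20 ← stereoinvertive alkenyl–allyl coupling (C5–C6) of the (Z)-alkenylzinc from iodide 17 with the (R)-allylic pivalate 11.
3. 11 ← allylic oxidation and three carbonyl olefinations from (R)-4-methylpent-3-en-2-yl pivalate 3.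
4. 3 ← enantioselective Markovnikov hydroacyloxylation of 4-methylpenta-1,3-diene 1 with pivalic acid 2; this C–O bond formation sets the only stereocentre that is carried into the cycloaddition.
5. 17 ← prop-2-yn-1-ol 12 by anti-carbomagnesiation/iodination, then oxidation–Wittig.

Assumption: open-chain compounds 20 and 21 are numbered from the carboxyl carbon (C1); ylides 6, 8 and 15 and phosphonate 10 are bought.

**Route**

Step 1
Reactants: 1 4-methylpenta-1,3-diene; 2 pivalic acid
Product: 3 (2R)-4-methylpent-3-en-2-yl pivalate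
Conditions: Pd2(dba)3 (cat.), (R,R)-DACH-phenyl Trost ligand (cat.), PhMe, 0 °C; diene charged in slight excess, surplus distilled off unchanged
Reagents that add atoms: none
Why: Proposed new method: enantioselective Markovnikov 1,2-hydroacyloxylation of a terminal 1,3-diene, a 1:1 addition in which the O–H of the acid adds across the vinyl group and every atom of 1 and 2 is kept in 3; zerovalent palladium on the vinyl group is protonated by PivOH at the terminal CH2 to give a cationic 1,1,3-trimethyl-π-allyl complex whose diastereomers equilibrate by π–σ–π through the CMe2 terminus, and pivalate then attacks outer-sphere, anti to Pd, at the less hindered CHMe terminus inside the chiral pocket, so the C–O bond formation sets C2 as R (the antipodal ligand is used if the sense is reversed); the chelating bisphosphine leaves no site for a second diene, which shuts down telomerisation, any tertiary ester re-ionises and funnels to 3, and the secondary pivalate is a poor leaving group that the small surplus of diene keeps off the metal, so the ee is kinetic; closest known reactions are Pd-catalysed enantioselective hydroamination of 1,3-dienes, Pd-catalysed addition of carboxylic acids to allenes and deracemising allylic substitution by carboxylates.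

Step 2
Reactants: 3 (2R)-4-methylpent-3-en-2-yl pivalate
Product: 5 (2E,4R)-2-methyl-4-(pivaloyloxy)pent-2-enal, via allylic alcohol 4 (not isolated)
Conditions: SeO2 (1.5 equiv), pyridine (0.5 equiv), 1,4-dioxane, 80 °C
Reagents that add atoms: selenium dioxide, O=[Se]=O
Why: Riley allylic oxidation (ene reaction then [2,3]-shift) attacks the more substituted alkene end and oxidises the (E)-methyl selectively, as in the prenyl acetate to (E)-4-acetoxy-2-methylbut-2-enal case, and the buffered medium leaves the C–O stereocentre untouched.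

Step 3
Reactants: 5 (2E,4R)-2-methyl-4-(pivaloyloxy)pent-2-enal; 6 2-(triphenylphosphoranylidene)butanal
Product: 7 (2E,4E,6R)-2-ethyl-4-methyl-6-(pivaloyloxy)hepta-2,4-dienal
Conditions: 6 (1.3 equiv), PhMe, 90 °C
Reagents that add atoms: none
Why: Wittig olefination with a formyl-stabilised ylide gives the (E)-α-ethyl enal, and the more conjugated, more hindered product reacts more slowly than 5, so mono-homologation prevails.

Step 4
Reactants: 7 (2E,4E,6R)-2-ethyl-4-methyl-6-(pivaloyloxy)hepta-2,4-dienal; 8 2-(triphenylphosphoranylidene)propanal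
Product: 9 (2E,4E,6E,8R)-4-ethyl-2,6-dimethyl-8-(pivaloyloxy)nona-2,4,6-trienal
Conditions: 8 (1.3 equiv), PhMe, 90 °C
Reagents that add atoms: none
Why: A second E-selective Wittig homologation with a formyl-stabilised ylide under neutral conditions, which the pivalate and the stereocentre tolerate.

Step 5
Reactants: 9 (2E,4E,6E,8R)-4-ethyl-2,6-dimethyl-8-(pivaloyloxy)nona-2,4,6-trienal; 10 diethyl benzylphosphonate
Product: 11 (2R,3E,5E,7E,9E)-6-ethyl-4,8-dimethyl-10-phenyldeca-3,5,7,9-tetraen-2-yl pivalate
Conditions: 10, NaN(SiMe3)2, THF, −78 °C; then 9, −78 °C→rt; chromatography on Et3N-deactivated silica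
Reagents that add atoms: none
Why: Horner–Wadsworth–Emmons olefination with the benzylphosphonate anion gives the (E)-styryl terminus, and the hindered pivalate is not attacked at low temperature.

Step 6
Reactants: 12 prop-2-yn-1-ol
Product: 14 (Z)-3-iodo-2-methylprop-2-en-1-ol, via alkenylmagnesium alkoxide 13 (not isolated)
Conditions: MeMgBr (2.5 equiv), CuI (10 mol%), THF, −10 °C→rt; then I2, −78→0 °C
Reagents that add atoms: methylmagnesium bromide, C[Mg]Br; iodine, II
Why: Copper-catalysed alkoxide-directed anti-carbomagnesiation (Duboudin type) places magnesium cis to the CH2O group in a five-membered chelate, and iodinolysis with retention gives the Z-iodide.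

Step 7
Reactants: 14 (Z)-3-iodo-2-methylprop-2-en-1-ol; 15 methyl 2-(triphenylphosphoranylidene)propanoate
Product: 17 methyl (2E,4Z)-5-iodo-2,4-dimethylpenta-2,4-dienoate, via (Z)-3-iodo-2-methylprop-2-enal 16 (not isolated)
Conditions: MnO2 (15 equiv), 15 (1.3 equiv), CH2Cl2, 40 °C
Reagents that add atoms: none
Why: Tandem MnO2 oxidation–Wittig olefination traps the isomerisation-prone (Z)-β-iodo enal as it forms, the stabilised ylide gives the 2E alkene and the Z-iodide geometry is preserved.

Step 8
Reactants: 17 methyl (2E,4Z)-5-iodo-2,4-dimethylpenta-2,4-dienoate; 11 (2R,3E,5E,7E,9E)-6-ethyl-4,8-dimethyl-10-phenyldeca-3,5,7,9-tetraen-2-yl pivalate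
Product: 20 methyl (2E,4Z,6S,7E,9E,11E,13E)-10-ethyl-2,4,6,8,12-pentamethyl-14-phenyltetradeca-2,4,7,9,11,13-hexaenoate, via alkenylmagnesium chloride 18 (not isolated), via alkenylzinc chloride 19 (not isolated)
Conditions: 17 (1.3 equiv), i-PrMgCl·LiCl, THF, −40 °C; ZnCl2, −40→0 °C; then 11, Pd2(dba)3 (2.5 mol%), P(2-furyl)3 (10 mol%), 0 °C→rt
Reagents that add atoms: none
Why: Negishi alkenyl–allyl coupling in which zerovalent palladium ionises the pivalate anti, the configurationally stable (Z)-alkenylzinc transmetalates and reductive elimination occurs on the palladium face at the CH(CH3) terminus (the only one that is not fully substituted, and the one that keeps the tetraene conjugated), so the (R) C–O centre becomes the (6S) C–C centre by net inversion with all alkene geometries retained.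

Step 9
Reactants: 20 methyl (2E,4Z,6S,7E,9E,11E,13E)-10-ethyl-2,4,6,8,12-pentamethyl-14-phenyltetradeca-2,4,7,9,11,13-hexaenoate
Product: 22 (1R,3aR,4R,5S,7aS)-5-ethyl-1,3,4,7-tetramethyl-5-[(1E,3E)-2-methyl-4-phenylbuta-1,3-dien-1-yl]-3a,4,5,7a-tetrahydro-1H-indene-4-carboxylic acid, via hexaenoic acid 21 (not isolated)
Conditions: LiOH·H2O (5 equiv), THF/MeOH/H2O, 0 °C→rt; AcOH to pH 4–5; PhMe, BHT (cat.), 80 °C, same flask
Reagents that add atoms: lithium hydroxide, [Li+].[OH-]
Why: Saponification followed by a biomimetic intramolecular Diels–Alder reaction of the C7–C10 diene with the C2=C3 dienophile, in which the 4Z tether pre-organises the chain, A(1,3) strain with the C8 methyl puts H6 in the diene plane so the dienophile adds anti to the C6 methyl, and the endo-CO2H/exo-tether transition state gives the trans ring fusion, which together with the E dienophile and E,E diene sets C3a, C4, C5 and C7a.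

**Compound list**
1 | 4-methylpenta-1,3-diene | C=CC=C(C)C | starting material
2 | pivalic acid | CC(C)(C)C(=O)O | starting material
3 | (2R)-4-methylpent-3-en-2-yl pivalate | C[C@@H](OC(=O)C(C)(C)C)C=C(C)C | intermediate
4 | (2R,3E)-5-hydroxy-4-methylpent-3-en-2-yl pivalate | C[C@@H](OC(=O)C(C)(C)C)/C=C(\C)CO | intermediate (not isolated)
5 | (2E,4R)-2-methyl-4-(pivaloyloxy)pent-2-enal | C[C@@H](OC(=O)C(C)(C)C)/C=C(\C)C=O | intermediate
6 | 2-(triphenylphosphoranylidene)butanal | CCC(C=O)=P(c1ccccc1)(c1ccccc1)c1ccccc1 | starting material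
7 | (2E,4E,6R)-2-ethyl-4-methyl-6-(pivaloyloxy)hepta-2,4-dienal | C[C@@H](OC(=O)C(C)(C)C)/C=C(C)/C=C(\CC)C=O | intermediate
8 | 2-(triphenylphosphoranylidene)propanal | CC(C=O)=P(c1ccccc1)(c1ccccc1)c1ccccc1 | starting material
9 | (2E,4E,6E,8R)-4-ethyl-2,6-dimethyl-8-(pivaloyloxy)nona-2,4,6-trienal | C[C@@H](OC(=O)C(C)(C)C)/C=C(C)/C=C(CC)/C=C(\C)C=O | intermediate
10 | diethyl benzylphosphonate | CCOP(=O)(Cc1ccccc1)OCC | starting material
11 | (2R,3E,5E,7E,9E)-6-ethyl-4,8-dimethyl-10-phenyldeca-3,5,7,9-tetraen-2-yl pivalate | C[C@@H](OC(=O)C(C)(C)C)/C=C(C)/C=C(CC)/C=C(C)/C=C/c1ccccc1 | intermediate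
12 | prop-2-yn-1-ol | C#CCO | starting material
13 | (Z)-[3-(bromomagnesiooxy)-2-methylprop-1-en-1-yl]magnesium bromide | Br[Mg]OC/C(C)=C\[Mg]Br | intermediate (not isolated)
14 | (Z)-3-iodo-2-methylprop-2-en-1-ol | OC/C(C)=C\I | intermediate
15 | methyl 2-(triphenylphosphoranylidene)propanoate | COC(=O)C(C)=P(c1ccccc1)(c1ccccc1)c1ccccc1 | starting material
16 | (Z)-3-iodo-2-methylprop-2-enal | O=C/C(C)=C\I | intermediate (not isolated)
17 | methyl (2E,4Z)-5-iodo-2,4-dimethylpenta-2,4-dienoate | COC(=O)/C(C)=C/C(C)=C\I | intermediate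
18 | [(1Z,3E)-5-methoxy-2,4-dimethyl-5-oxopenta-1,3-dien-1-yl]magnesium chloride | COC(=O)/C(C)=C/C(C)=C\[Mg]Cl | intermediate (not isolated)
19 | [(1Z,3E)-5-methoxy-2,4-dimethyl-5-oxopenta-1,3-dien-1-yl]zinc chloride | COC(=O)/C(C)=C/C(C)=C\[Zn]Cl | intermediate (not isolated)
20 | methyl (2E,4Z,6S,7E,9E,11E,13E)-10-ethyl-2,4,6,8,12-pentamethyl-14-phenyltetradeca-2,4,7,9,11,13-hexaenoate | COC(=O)/C(C)=C/C(C)=C\[C@@H](C)/C=C(C)/C=C(CC)/C=C(C)/C=C/c1ccccc1 | intermediate
21 | (2E,4Z,6S,7E,9E,11E,13E)-10-ethyl-2,4,6,8,12-pentamethyl-14-phenyltetradeca-2,4,7,9,11,13-hexaenoic acid | OC(=O)/C(C)=C/C(C)=C\[C@@H](C)/C=C(C)/C=C(CC)/C=C(C)/C=C/c1ccccc1 | intermediate (not isolated)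
22 | (1R,3aR,4R,5S,7aS)-5-ethyl-1,3,4,7-tetramethyl-5-[(1E,3E)-2-methyl-4-phenylbuta-1,3-dien-1-yl]-3a,4,5,7a-tetrahydro-1H-indene-4-carboxylic acid | CC[C@]1(/C=C(C)/C=C/c2ccccc2)C=C(C)[C@H]2[C@H](C)C=C(C)[C@@H]2[C@@]1(C)C(=O)O | target

**Step count and risks**
Total steps: 9. Longest linear sequence: 7 (steps 1, 2, 3, 4, 5, 8, 9).

Three steps most likely to fail:

Step 1 (proposed new reaction). The risks are attack at the tertiary allyl terminus, low ee, diene telomerisation, and erosion of ee if palladium re-ionises the product. Fallback with known chemistry, setting out from pivalic acid 2 and coming back at 3: commercial mesityl oxide is reduced with (S)-Me-CBS oxazaborolidine and catecholborane in PhMe at −78 °C (Corey–Bakshi–Shibata reduction) to (R)-4-methylpent-3-en-2-ol F1, which is esterified with 2 (DCC, DMAP, CH2Cl2, Steglich conditions) to give 3.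

Step 8. The pivalate 11 ionises easily, so it may racemise before or during coupling; β-hydride elimination to a pentaene and coupling at another allyl position are also possible. Fallback, setting out from enal 5 and alkenylzinc 19 (made from 17 as in step 8) and coming back at 20: the union is made early, on the electron-poor γ-pivaloyloxy enal, whose allyl termini are clearly differentiated. The same Pd-catalysed Negishi coupling of 19 with 5 (inversion, bond formation distal to the formyl group) gives methyl (2E,4Z,6R,7E)-2,4,6,8-tetramethyl-9-oxonona-2,4,7-trienoate F2. Wittig reaction with 6 gives methyl (2E,4Z,6S,7E,9E)-10-formyl-2,4,6,8-tetramethyldodeca-2,4,7,9-tetraenoate F3. Wittig reaction with 8 gives methyl (2E,4Z,6S,7E,9E,11E)-10-ethyl-2,4,6,8,12-pentamethyl-13-oxotrideca-2,4,7,9,11-pentaenoate F4. Horner–Wadsworth–Emmons reaction with 10 then gives 20; compound 11 is bypassed.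

Step 9. Hydroxide may deprotonate the doubly allylic C6–H (loss of ee or conjugation of the skipped diene), and the cycloaddition may give cis-fused or facial isomers, or compete with a [1,5]-hydrogen shift. Fallback, setting out from 20 and coming back at 22: the cycloaddition is run first on the neutral ester (PhMe, BHT, 90 °C) to give methyl (1R,3aR,4R,5S,7aS)-5-ethyl-1,3,4,7-tetramethyl-5-[(1E,3E)-2-methyl-4-phenylbuta-1,3-dien-1-yl]-3a,4,5,7a-tetrahydro-1H-indene-4-carboxylate F5. This hindered ester has no enolisable centre and is cleaved by SN2 dealkylation at the methyl carbon (LiI, pyridine, 110 °C; acidic work-up) to give 22.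

**Further compounds**
F1 | step 1 | (R)-4-methylpent-3-en-2-ol | C[C@@H](O)C=C(C)C
F2 | step 8 | methyl (2E,4Z,6R,7E)-2,4,6,8-tetramethyl-9-oxonona-2,4,7-trienoate | COC(=O)/C(C)=C/C(C)=C\[C@@H](C)/C=C(\C)C=O
F3 | step 8 | methyl (2E,4Z,6S,7E,9E)-10-formyl-2,4,6,8-tetramethyldodeca-2,4,7,9-tetraenoate | COC(=O)/C(C)=C/C(C)=C\[C@@H](C)/C=C(C)/C=C(\CC)C=O
F4 | step 8 | methyl (2E,4Z,6S,7E,9E,11E)-10-ethyl-2,4,6,8,12-pentamethyl-13-oxotrideca-2,4,7,9,11-pentaenoate | COC(=O)/C(C)=C/C(C)=C\[C@@H](C)/C=C(C)/C=C(CC)/C=C(\C)C=O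
F5 | step 9 | methyl (1R,3aR,4R,5S,7aS)-5-ethyl-1,3,4,7-tetramethyl-5-[(1E,3E)-2-methyl-4-phenylbuta-1,3-dien-1-yl]-3a,4,5,7a-tetrahydro-1H-indene-4-carboxylate | CC[C@]1(/C=C(C)/C=C/c2ccccc2)C=C(C)[C@H]2[C@H](C)C=C(C)[C@@H]2[C@@]1(C)C(=O)OC
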